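The target hides an aldol. In the δ-lactone (ring B) the benzylic carbon C4 is bonded to the oxygen-bearing carbon C3, and the ring oxygen O2 sits where an aldehyde oxygen would end up. The plan therefore cuts C3–C4 and C1–O2 together. One catalytic enantioselective aldol–lactonisation joins an enolisable anhydride, 8-acetoxyisochromane-1,3-dione (ring A fused to a six-membered anhydride), to (2E,4E)-octadeca-2,4-dienal. It closes ring B, sets C3 and leaves a carboxyl group on C4 as a traceless activator. A thiol-free radical reduction then removes that group and mild methanolysis frees the phenol, so the ionisable dienylic C3–O2 bond never meets a Lewis acid.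

Key step: step 7

Assumption: the quinine-derived squaramide is taken to guide the enolate to the Re face of the dienal, as (3S,4R)-11 requires. If the first run shows the opposite sense, the quinidine-derived pseudo-enantiomer is used and nothing else changes.

Design notes
- **Phenol protection.** C3–O2 is the ester bond of a pentadienyl-type carbinol. A boron or aluminium halide chelated to the C1 carbonyl could ionise it, at the cost of the C3 configuration or of the ring. The methyl ether of commercial acid 1 is therefore cleaved in step 2, before anything sensitive exists. The phenol then travels as an acetate, which acetic anhydride installs while it closes the anhydride. The acetate also makes C4–H more acidic and C1 more electrophilic.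
- **Removal of the C4 carboxyl group.**
  - Heat and base are excluded, because a C4 carboxylate or carbanion can expel the C3–O2 carboxylate and give an achiral trienylbenzoic acid.
  - Chains carried by thiyl or stannyl radicals, strongly oxidising photocatalysts and sensitisers of high triplet energy are excluded, because each attacks or isomerises a conjugated diene.
  - The redox-active ester/Hantzsch ester pair avoids all of these.
  - The only cyclisation open to the C4 radical (3-exo onto C1′) is reversible and returns the same benzylic radical.
- **Stereochemical bookkeeping.** C3 keeps one spatial arrangement from 10 to 14. Its descriptor is S while C4 bears a carboxyl-type carbon and R after step 9, only because the ranking of C4 and C1′ is inverted. C4 is erased, but the cis isomer formed in the aldol event need not share the C3 configuration of the trans isomer. It is therefore removed at the stage of 11.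

Step 1
Reactants: 1 2-methoxy-6-methylbenzoic acid
Product: 2 2-(carboxymethyl)-6-methoxybenzoic acid
Conditions: LiN(i-Pr)2 (3 equiv), THF, −78 to 0 °C; CO2 (excess), −78 °C; aq. HCl
Reagents that add atoms: carbon dioxide, O=C=O
Why: Lateral lithiation–carboxylation of an o-toluic acid: the lithium carboxylate guides the amide base to the ortho methyl group and stabilises the benzylic carbanion, which takes up CO2, while the extra base absorbs the more acidic CH2 proton of the arylacetate as it forms.

Step 2
Reactants: 2 2-(carboxymethyl)-6-methoxybenzoic acid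
Product: 3 2-(carboxymethyl)-6-hydroxybenzoic acid
Conditions: BBr3 (4 equiv), CH2Cl2, −78 °C to rt; H2O
Reagents that add atoms: none
Why: Lewis-acid cleavage of an aryl methyl ether, assisted by chelation of boron to the neighbouring carboxyl group, is run at this early stage because the substrate holds nothing that an acid could damage.

Step 3
Reactants: 3 2-(carboxymethyl)-6-hydroxybenzoic acid
Product: 4 1,3-dioxoisochroman-8-yl acetate (8-acetoxyisochromane-1,3-dione)
Conditions: Ac2O (neat), 100 °C; evaporate; recrystallise from toluene
Reagents that add atoms: acetic anhydride, CC(=O)OC(C)=O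
Why: Hot acetic anhydride without base should close the six-membered cyclic anhydride by dehydration and O-acetylate the phenol in the same operation, as it does with hydroxyphthalic acids, and the absence of pyridine-type bases suppresses C-acetylation at the enolisable C4.

Step 4
Reactants: 5 tetradecanal; 6 triethyl 4-phosphonocrotonate
Product: 7 ethyl (2E,4E)-octadeca-2,4-dienoate
Conditions: LiN(SiMe3)2 (1.1 equiv), THF, −78 °C to rt; aq. NH4Cl
Reagents that add atoms: none
Why: Vinylogous Horner–Wadsworth–Emmons olefination: the stabilised phosphonate anion reacts through the carbon next to phosphorus, the reversible addition favours the E geometry of the new C4=C5 bond, and the C2=C3 bond comes in as E from reagent 6.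

Step 5
Reactants: 7 ethyl (2E,4E)-octadeca-2,4-dienoate
Product: 8 (2E,4E)-octadeca-2,4-dien-1-ol
Conditions: i-Bu2AlH (2.3 equiv), CH2Cl2, −78 to 0 °C; aq. Rochelle salt
Reagents that add atoms: none
Why: i-Bu2AlH reduces the conjugated ester by 1,2-hydride delivery through the aldehyde to the primary dienol and leaves the diene and its geometry untouched.

Step 6
Reactants: 8 (2E,4E)-octadeca-2,4-dien-1-ol
Product: 9 (2E,4E)-octadeca-2,4-dienal
Conditions: MnO2 (activated, excess), CH2Cl2, rt
Reagents that add atoms: none
Why: Activated MnO2 oxidises allylic and dienylic alcohols selectively under neutral heterogeneous conditions, so the dienal should form without over-oxidation or loss of E,E geometry.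

Step 7
Reactants: 4 1,3-dioxoisochroman-8-yl acetate; 9 (2E,4E)-octadeca-2,4-dienal
Product: 11 (3S,4R)-8-acetoxy-3-[(1E,3E)-heptadeca-1,3-dien-1-yl]-1-oxoisochromane-4-carboxylic acid (trans), via aldol adduct 10 (not isolated)
Conditions: 3-{[3,5-bis(trifluoromethyl)phenyl]amino}-4-{[(8α,9S)-6′-methoxycinchonan-9-yl]amino}cyclobut-3-ene-1,2-dione (10 mol%), MTBE, −20 °C; wash with cold 1 M HCl; SiO2 (eluent with 1% AcOH) to remove the cis isomer
Reagents that add atoms: none
Why: The quinuclidine nitrogen deprotonates the acidic benzylic CH2 of 4 while the two squaramide N–H bonds bind the aldehyde oxygen of 9, so the enolate carbon C4 adds to the carbonyl carbon inside a chiral ion pair and forms C3–C4 (adduct 10). The alkoxide of 10 then attacks the aryl-bound carbonyl C1 in a 6-exo-trig acyl substitution that closes ring B (C1–O2) and expels the aliphatic carboxylate, which ends as the C4 acid and makes the reversible aldol step irreversible, whereas attack at the other carbonyl would need a four-membered ring. The closest known reaction type is the squaramide-catalysed formal [4+2] cycloaddition of homophthalic anhydrides with aldehydes, the oxygen counterpart of the Castagnoli–Cushman reaction. C3 is set by the catalyst, which leaves only the Re face of the bound aldehyde open, and C4 follows from the anti placement of the dienyl and carboxyl groups in the same transition state (trans), although it is erased in step 9. The step needs carbonyl attack rather than 1,4- or 1,6-addition, which is secured by hydrogen-bond activation at the carbonyl oxygen, by the lack of an α-hydrogen in 9 and by the fast lactonisation that drains only the 1,2-adduct. The electron-poor 8-acetoxy group supports both events, since it raises the acidity of C4–H and the electrophilicity of C1 compared with an 8-alkoxy group.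

Step 8
Reactants: 11 (3S,4R)-8-acetoxy-3-[(1E,3E)-heptadeca-1,3-dien-1-yl]-1-oxoisochromane-4-carboxylic acid
Product: 12 1,3-dioxoisoindolin-2-yl (3S,4R)-8-acetoxy-3-[(1E,3E)-heptadeca-1,3-dien-1-yl]-1-oxoisochromane-4-carboxylate
Conditions: N-hydroxyphthalimide (1.1 equiv), N,N′-diisopropylcarbodiimide (1.1 equiv), CH2Cl2, 0 °C to rt, no amine base; filter; short SiO2 plug
Reagents that add atoms: N-hydroxyphthalimide, O=C1c2ccccc2C(=O)N1O
Why: Carbodiimide esterification (Steglich type, here without DMAP) should give the redox-active ester, the omission of any amine base keeps the acidified C4–H from starting a β-elimination of the lactone carboxylate, and epimerisation at C4 would be of no consequence.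

Step 9
Reactants: 12 1,3-dioxoisoindolin-2-yl (3S,4R)-8-acetoxy-3-[(1E,3E)-heptadeca-1,3-dien-1-yl]-1-oxoisochromane-4-carboxylate
Product: 13 (3R)-3-[(1E,3E)-heptadeca-1,3-dien-1-yl]-1-oxoisochroman-8-yl acetate
Conditions: Hantzsch ester (diethyl 2,6-dimethyl-1,4-dihydropyridine-3,5-dicarboxylate, 2 equiv), Ru(bpy)3(PF6)2 (1 mol%), degassed CH2Cl2, blue LEDs (450 nm), rt
Reagents that add atoms: none
Why: Photoreductive decarboxylation of an N-(acyloxy)phthalimide: electron transfer breaks the N–O bond, CO2 leaves, and the benzylic C4 radical takes a hydrogen atom from the dihydropyridine, so that no radical able to add to the diene is present, C4 becomes a CH2 group and the untouched C3 keeps its arrangement (now named R).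

Step 10
Reactants: 13 (3R)-3-[(1E,3E)-heptadeca-1,3-dien-1-yl]-1-oxoisochroman-8-yl acetate
Product: 14 (3R)-3-[(1E,3E)-heptadeca-1,3-dien-1-yl]-8-hydroxyisochroman-1-one
Conditions: K2CO3 (0.3 equiv), MeOH–THF, 0 °C; aq. NH4Cl
Reagents that add atoms: none
Why: Carbonate-catalysed transesterification removes the activated aryl acetate much faster than methoxide can attack the lactone carbonyl, which is flanked by two ortho substituents, and since neither acid nor Lewis acid is present the dienylic C3–O2 bond and the (R) centre should stay intact.

Compound list
1 | 2-methoxy-6-methylbenzoic acid | COc1cccc(C)c1C(=O)O | starting material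
2 | 2-(carboxymethyl)-6-methoxybenzoic acid | COc1cccc(CC(=O)O)c1C(=O)O | intermediate
3 | 2-(carboxymethyl)-6-hydroxybenzoic acid | Oc1cccc(CC(=O)O)c1C(=O)O | intermediate
4 | 1,3-dioxoisochroman-8-yl acetate (8-acetoxyisochromane-1,3-dione) | CC(=O)Oc1cccc2CC(=O)OC(=O)c12 | intermediate
5 | tetradecanal | CCCCCCCCCCCCCC=O | starting material
6 | triethyl 4-phosphonocrotonate | CCOC(=O)/C=C/CP(=O)(OCC)OCC | starting material
7 | ethyl (2E,4E)-octadeca-2,4-dienoate | CCCCCCCCCCCCC/C=C/C=C/C(=O)OCC | intermediate
8 | (2E,4E)-octadeca-2,4-dien-1-ol | CCCCCCCCCCCCC/C=C/C=C/CO | intermediate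
9 | (2E,4E)-octadeca-2,4-dienal | CCCCCCCCCCCCC/C=C/C=C/C=O | intermediate
10 | (4R)-4-[(1S,2E,4E)-1-hydroxyoctadeca-2,4-dien-1-yl]-1,3-dioxoisochroman-8-yl acetate (aldol adduct) | CCCCCCCCCCCCC/C=C/C=C/[C@H](O)[C@@H]1C(=O)OC(=O)c2c(OC(C)=O)cccc12 | intermediate
11 | (3S,4R)-8-acetoxy-3-[(1E,3E)-heptadeca-1,3-dien-1-yl]-1-oxoisochromane-4-carboxylic acid | CCCCCCCCCCCCC/C=C/C=C/[C@H]1[C@H](C(=O)O)c2cccc(OC(C)=O)c2C(=O)O1 | intermediate
12 | 1,3-dioxoisoindolin-2-yl (3S,4R)-8-acetoxy-3-[(1E,3E)-heptadeca-1,3-dien-1-yl]-1-oxoisochromane-4-carboxylate | CCCCCCCCCCCCC/C=C/C=C/[C@H]1[C@H](C(=O)ON3C(=O)c4ccccc4C3=O)c2cccc(OC(C)=O)c2C(=O)O1 | intermediate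
13 | (3R)-3-[(1E,3E)-heptadeca-1,3-dien-1-yl]-1-oxoisochroman-8-yl acetate | CCCCCCCCCCCCC/C=C/C=C/[C@H]1Cc2cccc(OC(C)=O)c2C(=O)O1 | intermediate
14 | (3R)-3-[(1E,3E)-heptadeca-1,3-dien-1-yl]-8-hydroxyisochroman-1-one (CNP0165705.1) | CCCCCCCCCCCCC/C=C/C=C/[C@H]1Cc2cccc(O)c2C(=O)O1 | target

Total step count: 10.

Longest linear sequence: 7 steps. This holds for steps 1, 2, 3, 7, 8, 9, 10 and equally for steps 4, 5, 6, 7, 8, 9, 10.

Steps most likely to fail

**Step 7.** Facial selectivity may be poor on a slim, flexible dienal, and the uncatalysed background reaction may erode it further.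
- The fallback gives up asymmetric induction in favour of separation. It sets out from 4 and 9 and comes back at 11.
- The annulation is run with an achiral tertiary amine (i-Pr2NEt, CH2Cl2, 0 °C). This should give the racemic trans acid, that is 11 together with its antipode (3R,4S)-8-acetoxy-3-[(1E,3E)-heptadeca-1,3-dien-1-yl]-1-oxoisochromane-4-carboxylic acid F1.
- The two are parted by preparative supercritical-fluid chromatography on a chiral stationary phase with an acidic modifier.
- Should conjugate addition be the cause of failure, the detour given under step 9 applies instead.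

**Step 9.** Hydrogen-atom transfer to the stabilised benzylic radical may be outrun in two ways. The radical may add to the diene of a second molecule, or it may be reduced further to a carbanion that expels the lactone carboxylate.
- The fallback abandons the carboxyl activator. It sets out from 1 and 7 and comes back at 14.
- Acid 1 is demethylated (BBr3, CH2Cl2) to 2-hydroxy-6-methylbenzoic acid F2. This is condensed with acetone (TFAA, TFA) to 2,2,5-trimethyl-4H-1,3-benzodioxin-4-one F3.
- Ester 7 is converted (MeNH(OMe)·HCl, i-PrMgCl, THF, −20 °C) into (2E,4E)-N-methoxy-N-methyloctadeca-2,4-dienamide F4.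
- Lateral lithiation of F3 (LiN(i-Pr)2, THF, −78 °C) and acylation by F4 should give 2,2-dimethyl-5-[(3E,5E)-2-oxononadeca-3,5-dien-1-yl]-4H-1,3-benzodioxin-4-one F5.
- Corey–Bakshi–Shibata reduction follows ((S)-2-methyl-CBS-oxazaborolidine, catecholborane, toluene, −78 °C), with the dienyl arm acting as the large group. It should give 5-[(2R,3E,5E)-2-hydroxynonadeca-3,5-dien-1-yl]-2,2-dimethyl-4H-1,3-benzodioxin-4-one F6.
- A catalytic amount of NaH in THF at 0 °C then lets the alkoxide attack the dioxinone carbonyl. This closes ring B, releases acetone and uncovers the phenol.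
- The same detour also answers trouble in step 8.

**Step 4.** Geometry may leak at the new C4=C5 double bond. This cannot be repaired later, because the isomers travel together.
- The fallback replaces the single four-carbon olefination by two two-carbon olefinations, each with a purification. It sets out from 5 and comes back at 7.
- Horner–Wadsworth–Emmons reaction of 5 with triethyl phosphonoacetate (LiCl, DBU, MeCN, Masamune–Roush conditions) should give ethyl (E)-hexadec-2-enoate F7.
- i-Bu2AlH should give (E)-hexadec-2-en-1-ol F8, and MnO2 should give (E)-hexadec-2-enal F9.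
- A second olefination with the same phosphonate leads to 7.

Further compounds
F1 | step 7 | (3R,4S)-8-acetoxy-3-[(1E,3E)-heptadeca-1,3-dien-1-yl]-1-oxoisochromane-4-carboxylic acid | CCCCCCCCCCCCC/C=C/C=C/[C@@H]1[C@@H](C(=O)O)c2cccc(OC(C)=O)c2C(=O)O1
F2 | step 9 | 2-hydroxy-6-methylbenzoic acid | Cc1cccc(O)c1C(=O)O
F3 | step 9 | 2,2,5-trimethyl-4H-1,3-benzodioxin-4-one | Cc1cccc2OC(C)(C)OC(=O)c12
F4 | step 9 | (2E,4E)-N-methoxy-N-methyloctadeca-2,4-dienamide | CCCCCCCCCCCCC/C=C/C=C/C(=O)N(C)OC
F5 | step 9 | 2,2-dimethyl-5-[(3E,5E)-2-oxononadeca-3,5-dien-1-yl]-4H-1,3-benzodioxin-4-one | CCCCCCCCCCCCC/C=C/C=C/C(=O)Cc1cccc2OC(C)(C)OC(=O)c12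
F6 | step 9 | 5-[(2R,3E,5E)-2-hydroxynonadeca-3,5-dien-1-yl]-2,2-dimethyl-4H-1,3-benzodioxin-4-one | CCCCCCCCCCCCC/C=C/C=C/[C@H](O)Cc1cccc2OC(C)(C)OC(=O)c12
F7 | step 4 | ethyl (E)-hexadec-2-enoate | CCCCCCCCCCCCC/C=C/C(=O)OCC
F8 | step 4 | (E)-hexadec-2-en-1-ol | CCCCCCCCCCCCC/C=C/CO
F9 | step 4 | (E)-hexadec-2-enal | CCCCCCCCCCCCC/C=C/C=O
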